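The cyclohexene is disconnected at its only ring olefin, the trisubstituted C2=C3 bond (CH=C(CH3)) next to the aryl-bearing methine C1. Ring-closing olefin metathesis of an open-chain 1,7-diene, with a vinyl group on the benzylic carbon and an isopropenyl group at the end of the chain, forms this bond and the six-membered ring in one operation with loss of ethene. The precursor is a γ,δ-unsaturated aldehyde that already holds both stereocentres, the quaternary carbon (methyl, formyl, 3-methylbut-3-enyl) and the adjacent coumarinyl methine, set together by iridium/amine dual-catalytic α-allylation of a racemic α-branched aldehyde. The formyl group then becomes the E-styryl link by methylenation and Heck arylation.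

Key step: step 6

Remark on the chemistry: 1 and 6 are taken as commercial; in step 5 the ligand enantiomer on iridium and the pseudoenantiomer of the cinchona amine are those that lead to (2S,3R)-9, the sense of induction being assigned by analogy with aryl vinyl carbinols and α-branched aldehydes.

Step 1
Reactants: 1 5-bromo-2-hydroxy-4-methoxybenzaldehyde
Product: 3 6-bromo-7-methoxy-2H-chromen-2-one, via cinnamate ester 2 (not isolated)
Conditions: Ph3P=CHCO2Et, N,N-diethylaniline, reflux
Reagents that add atoms: ethyl (triphenylphosphoranylidene)acetate, CCOC(=O)C=P(c1ccccc1)(c1ccccc1)c1ccccc1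
Why: Wittig olefination of the salicylaldehyde with the stabilised ylide, then thermal E/Z equilibration and lactonisation of the 2-hydroxycinnamate in the same pot (one-pot coumarin synthesis); no stereocentre is formed.

Step 2
Reactants: 3 6-bromo-7-methoxy-2H-chromen-2-one
Product: 4 7-methoxy-2-oxo-2H-chromene-6-carbaldehyde
Conditions: Pd(OAc)2 (1 mol%), di(1-adamantyl)-n-butylphosphine (3 mol%), TMEDA, CO/H2 (1:1, 5 bar), toluene, 100 °C
Reagents that add atoms: carbon monoxide, [C-]#[O+]
Why: Palladium-catalysed reductive carbonylation (formylation) of the aryl bromide by oxidative addition to zerovalent palladium, CO insertion and hydrogenolysis of the acyl-palladium species; the lactone and its enoate olefin should be inert to syngas under these conditions.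

Step 3
Reactants: 4 7-methoxy-2-oxo-2H-chromene-6-carbaldehyde
Product: 5 6-(1-hydroxyprop-2-en-1-yl)-7-methoxy-2H-chromen-2-one (racemic)
Conditions: CH2=CHMgBr (1.1 equiv), THF, −78 °C; aq NH4Cl
Reagents that add atoms: vinylmagnesium bromide, C=C[Mg]Br
Why: 1,2-addition of the vinyl Grignard reagent to the aldehyde, which is far more electrophilic than the lactone carbonyl at −78 °C; the carbinol is made racemic on purpose, since both enantiomers converge on one allyl-iridium intermediate in step 5.

Step 4
Reactants: 6 5-methylhex-5-en-2-one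
Product: 8 2,5-dimethylhex-5-enal (racemic), via enol ether 7 (not isolated)
Conditions: Ph3P(CH2OMe)Cl, KOtBu, THF, 0 °C → rt; then aq HCl (2 M), THF, rt
Reagents that add atoms: (methoxymethyl)triphenylphosphonium chloride, COC[P+](c1ccccc1)(c1ccccc1)c1ccccc1.[Cl-]; water, O
Why: Wittig methoxymethylenation of the methyl ketone and mild acid hydrolysis of the enol ether (one-carbon homologation to the α-branched aldehyde); the α-stereocentre is left racemic because it is erased on enamine formation in step 5.

Step 5
Reactants: 8 2,5-dimethylhex-5-enal (racemic, 3 equiv); 5 6-(1-hydroxyprop-2-en-1-yl)-7-methoxy-2H-chromen-2-one (racemic)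
Product: 9 (2S,3R)-3-(7-methoxy-2-oxo-2H-chromen-6-yl)-2-methyl-2-(3-methylbut-3-en-1-yl)pent-4-enal
Conditions: [Ir(cod)Cl]2 (3 mol%), BINOL-derived phosphoramidite–olefin ligand 4-(dibenzo[b,f]azepin-5-yl)dinaphtho[2,1-d:1',2'-f][1,3,2]dioxaphosphepine (12 mol%), 9-amino-9-deoxy-epi-cinchona primary amine (10 mol%), Cl3CCO2H (50 mol%), ClCH2CH2Cl, 25 °C
Reagents that add atoms: none
Why: Stereodivergent iridium/amine dual catalysis (α-allylation of an α-branched aldehyde with an aryl vinyl carbinol): the acid promoter ionises 5 with loss of water to an allyl-iridium complex, whose branched terminus is attacked by the enamine of 8, the ligand on iridium fixing the benzylic centre C3 (R) and the amine shielding one enamine face to fix the quaternary centre C2 (S).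

Step 6
Reactants: 9 (2S,3R)-3-(7-methoxy-2-oxo-2H-chromen-6-yl)-2-methyl-2-(3-methylbut-3-en-1-yl)pent-4-enal
Product: 10 (1S,2R)-2-(7-methoxy-2-oxo-2H-chromen-6-yl)-1,4-dimethylcyclohex-3-ene-1-carbaldehyde
Conditions: second-generation Grubbs catalyst (H2IMes)(PCy3)Cl2Ru=CHPh (5 mol%), 1,4-benzoquinone (10 mol%), CH2Cl2 (0.01 M), 40 °C
Reagents that add atoms: none
Why: Olefin metathesis through ruthenacyclobutanes: the ruthenium benzylidene exchanges onto the monosubstituted vinyl group, the new alkylidene adds intramolecularly to the 1,1-disubstituted isopropenyl olefin, and cycloreversion releases the trisubstituted ring olefin while ethene escapes and drives the reaction. The closest known reaction type is the ring-closing metathesis of vinyl/isopropenyl 1,7-dienes to 1-methylcyclohexenes with N-heterocyclic-carbene ruthenium catalysts. The one ring is closed in the ring-closing-metathesis mode as a six-membered carbocycle (both =CH2 termini expelled), helped by the gem-disubstitution at the quaternary carbon. No stereocentre is created; C2 and C3 of 9 are carried through unchanged, the quaternary centre being non-enolisable and the benzylic methine not being touched by the catalyst. The step needs chemoselectivity for the two terminal olefins over the coumarin C3=C4 bond, an electron-poor cis-disubstituted enoate inside a ring that should be inert to the catalyst, and only one ring size is possible because no third reactive olefin is present. It also needs freedom from migration of the benzylic vinyl group into conjugation, which 1,4-benzoquinone as scavenger of ruthenium hydrides and high dilution should secure.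

Step 7
Reactants: 10 (1S,2R)-2-(7-methoxy-2-oxo-2H-chromen-6-yl)-1,4-dimethylcyclohex-3-ene-1-carbaldehyde
Product: 11 6-[(1S,6R)-6-ethenyl-3,6-dimethylcyclohex-2-en-1-yl]-7-methoxy-2H-chromen-2-one
Conditions: Ph3PCH3Br (1.2 equiv), KHMDS, THF, −78 → 0 °C
Reagents that add atoms: methyltriphenylphosphonium bromide, C[P+](c1ccccc1)(c1ccccc1)c1ccccc1.[Br-]
Why: Wittig methylenation; the aldehyde has no α-hydrogen, so it cannot epimerise, and the non-stabilised ylide should react with the aldehyde much faster than with the lactone at low temperature.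

Step 8
Reactants: 11 6-[(1S,6R)-6-ethenyl-3,6-dimethylcyclohex-2-en-1-yl]-7-methoxy-2H-chromen-2-one; 3 6-bromo-7-methoxy-2H-chromen-2-one
Product: 12 6-[(1S,6R)-6-[(E)-2-(7-methoxy-2-oxo-2H-chromen-6-yl)ethenyl]-3,6-dimethylcyclohex-2-en-1-yl]-7-methoxy-2H-chromen-2-one
Conditions: Pd2(dba)3 (2.5 mol%), [HP(t-Bu)3]BF4 (10 mol%), Cy2NMe, 1,4-dioxane, 90 °C
Reagents that add atoms: none
Why: Mizoroki–Heck reaction in which the aryl-palladium species adds to the unsubstituted vinyl terminus and, the neighbouring carbon being quaternary, syn β-hydride elimination can only give the E-styryl olefin; the trisubstituted ring olefin and the coumarin C3=C4 bonds should not compete, and both stereocentres are untouched.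

Compound list
1 | 5-bromo-2-hydroxy-4-methoxybenzaldehyde | O=Cc1cc(Br)c(OC)cc1O | starting material
2 | ethyl (2E)-3-(5-bromo-2-hydroxy-4-methoxyphenyl)prop-2-enoate | CCOC(=O)/C=C/c1cc(Br)c(OC)cc1O | intermediate
3 | 6-bromo-7-methoxy-2H-chromen-2-one | COc1cc2oc(=O)ccc2cc1Br | intermediate
4 | 7-methoxy-2-oxo-2H-chromene-6-carbaldehyde | COc1cc2oc(=O)ccc2cc1C=O | intermediate
5 | 6-(1-hydroxyprop-2-en-1-yl)-7-methoxy-2H-chromen-2-one (racemic) | COc1cc2oc(=O)ccc2cc1C(O)C=C | intermediate
6 | 5-methylhex-5-en-2-one | CC(=O)CCC(C)=C | starting material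
7 | 1-methoxy-2,5-dimethylhexa-1,5-diene (E/Z mixture) | COC=C(C)CCC(C)=C | intermediate
8 | 2,5-dimethylhex-5-enal (racemic) | O=CC(C)CCC(C)=C | intermediate
9 | (2S,3R)-3-(7-methoxy-2-oxo-2H-chromen-6-yl)-2-methyl-2-(3-methylbut-3-en-1-yl)pent-4-enal | O=C[C@@](C)(CCC(C)=C)[C@H](C=C)c1cc2ccc(=O)oc2cc1OC | intermediate
10 | (1S,2R)-2-(7-methoxy-2-oxo-2H-chromen-6-yl)-1,4-dimethylcyclohex-3-ene-1-carbaldehyde (aryl cis to methyl, trans to formyl) | O=C[C@@]1(C)CCC(C)=C[C@@H]1c1cc2ccc(=O)oc2cc1OC | intermediate
11 | 6-[(1S,6R)-6-ethenyl-3,6-dimethylcyclohex-2-en-1-yl]-7-methoxy-2H-chromen-2-one | C=C[C@@]1(C)CCC(C)=C[C@@H]1c1cc2ccc(=O)oc2cc1OC | intermediate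
12 | 6-[(1S,6R)-6-[(E)-2-(7-methoxy-2-oxo-2H-chromen-6-yl)ethenyl]-3,6-dimethylcyclohex-2-en-1-yl]-7-methoxy-2H-chromen-2-one (CNP0415737.1) | COc1cc2oc(=O)ccc2cc1/C=C/[C@@]1(C)CCC(C)=C[C@@H]1c1cc2ccc(=O)oc2cc1OC | target

Total step count: 8. Longest linear sequence: 7 steps (steps 1, 2, 3, 5, 6, 7, 8); step 4 is a one-step side branch.

Steps most likely to fail

Step 5. The enamine of the α-methyl-α-alkyl aldehyde 8 may form without a clear E/Z preference, because methyl and the homoallyl chain differ little in size. Facial shielding by the amine would then no longer translate into one configuration at the quaternary carbon, so diastereocontrol at C2 erodes while the iridium-controlled C3 stays intact. The fallback fixes the quaternary centre by olefin geometry in a palladium-catalysed enantioselective allyl–allyl cross-coupling; it sets out from 5 and 6 and comes back to the route at 11, replacing steps 5 to 7. Carbinol 5 would be acylated (Boc2O, DMAP, CH2Cl2) to racemic tert-butyl 1-(7-methoxy-2-oxo-2H-chromen-6-yl)prop-2-en-1-yl carbonate F1. Ketone 6 would be olefinated (triethyl phosphonoacetate, NaH, THF; Horner–Wadsworth–Emmons) and the 2Z isomer, ethyl (2Z)-3,6-dimethylhepta-2,6-dienoate F2, separated from the 2E isomer. Reduction (DIBAL-H, CH2Cl2, −78 °C) would give (2Z)-3,6-dimethylhepta-2,6-dien-1-ol F3, and palladium-catalysed borylation with B2pin2 under geometry-retaining conditions would give 2-[(2Z)-3,6-dimethylhepta-2,6-dien-1-yl]-4,4,5,5-tetramethyl-1,3,2-dioxaborolane F4. Coupling of F1 with F4 (Pd2(dba)3, one enantiomer of 2,2'-bis(di-2-furylphosphino)-6,6'-dimethoxy-1,1'-biphenyl chosen for the 3S centre, CsF, THF/H2O, 60 °C) should join the two substituted allyl termini by 3,3'-reductive elimination. In the chair-like arrangement of the two allyl ligands the aryl group of the E-allyl unit and the methyl group of the Z-configured unit are both pseudo-equatorial, which should give 6-[(3S,4R)-4-ethenyl-4,7-dimethylocta-1,7-dien-3-yl]-7-methoxy-2H-chromen-2-one F5; the 2E boronate would lead to the C4 epimer. Ring-closing metathesis of F5 under the conditions of step 6 then gives 11 directly; the vinyl group on the quaternary carbon is the least accessible olefin, so closure should involve the benzylic vinyl and the isopropenyl group.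

Step 8. Carbopalladation of a vinyl group flanked by the quaternary carbon and the coumarinyl methine may be slow, so that reduction or homocoupling of 3, or arylation at a coumarin C3=C4 bond, consumes the aryl-palladium species. The fallback makes the styryl olefin by carbonyl olefination instead of cross-coupling; it sets out from 10 and 4 and comes back at 12, replacing steps 7 and 8. Aldehyde 4 would be reduced (NaBH4, MeOH/THF, 0 °C) to 6-(hydroxymethyl)-7-methoxy-2H-chromen-2-one F6, converted with PBr3 (CH2Cl2, 0 °C) into 6-(bromomethyl)-7-methoxy-2H-chromen-2-one F7, and heated with P(OEt)3 (Arbuzov reaction) to give diethyl [(7-methoxy-2-oxo-2H-chromen-6-yl)methyl]phosphonate F8. Deprotonation of F8 (NaHMDS, THF, −78 °C) and Horner–Wadsworth–Emmons reaction with 10 should give 12 with the E geometry usual for benzylic phosphonates.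

Step 2. Hydrodebromination through an aryl-palladium hydride may outrun CO insertion at this ortho-methoxy-substituted position. The fallback installs the formyl group by vinylation and oxidative cleavage instead of carbonylation; it sets out from 3 and comes back at 4. Suzuki–Miyaura coupling of 3 with potassium vinyltrifluoroborate (PdCl2(dppf), Et3N, n-PrOH, 90 °C) would give 6-ethenyl-7-methoxy-2H-chromen-2-one F9. Lemieux–Johnson cleavage (OsO4 cat., NaIO4, 2,6-lutidine, dioxane/H2O) of its styrene olefin, which should react ahead of the electron-poor lactone olefin, gives 4.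

Further compounds
F1 | step 5 | tert-butyl 1-(7-methoxy-2-oxo-2H-chromen-6-yl)prop-2-en-1-yl carbonate (racemic) | COc1cc2oc(=O)ccc2cc1C(OC(=O)OC(C)(C)C)C=C
F2 | step 5 | ethyl (2Z)-3,6-dimethylhepta-2,6-dienoate | CCOC(=O)/C=C(C)\CCC(C)=C
F3 | step 5 | (2Z)-3,6-dimethylhepta-2,6-dien-1-ol | OC/C=C(C)\CCC(C)=C
F4 | step 5 | 2-[(2Z)-3,6-dimethylhepta-2,6-dien-1-yl]-4,4,5,5-tetramethyl-1,3,2-dioxaborolane | CC1(C)OB(C/C=C(C)\CCC(C)=C)OC1(C)C
F5 | step 5 | 6-[(3S,4R)-4-ethenyl-4,7-dimethylocta-1,7-dien-3-yl]-7-methoxy-2H-chromen-2-one | C=C[C@@](C)(CCC(C)=C)[C@H](C=C)c1cc2ccc(=O)oc2cc1OC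
F6 | step 8 | 6-(hydroxymethyl)-7-methoxy-2H-chromen-2-one | COc1cc2oc(=O)ccc2cc1CO
F7 | step 8 | 6-(bromomethyl)-7-methoxy-2H-chromen-2-one | COc1cc2oc(=O)ccc2cc1CBr
F8 | step 8 | diethyl [(7-methoxy-2-oxo-2H-chromen-6-yl)methyl]phosphonate | CCOP(=O)(Cc1cc2ccc(=O)oc2cc1OC)OCC
F9 | step 2 | 6-ethenyl-7-methoxy-2H-chromen-2-one | COc1cc2oc(=O)ccc2cc1C=C
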